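**Retrosynthetic overview**

1. Methyl sarcoate 18 ⇒ 12-membered β-diketone 15 + methyl propiolate 16: a photochemical [2+2]/retro-aldol two-carbon ring expansion makes C3–C4 and C5–C6 and installs the ester-bearing C4=C5 last.
2. 15 ⇒ acyclic keto aldehyde 13: Nozaki–Hiyama–Kishi closure of C12–C13 from the (Z)-vinyl iodide, then oxidation to the Z-enone.
3. 13 ⇒ methyl ketone 5 + (R)-lactone 10: Claisen-type C-acylation forms C2–C3 and the β-diketone.
4. 5 ⇐ pent-4-yn-1-ol (Z-iodo-olefination, then carboalumination/acylation for the E-enone); 10 ⇐ (R)-α-phellandrene (oxidative cleavage, haloform, anhydride, regioselective reduction), the source of the only stereocentre.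
5. Ring order: the 12-membered carbocycle is closed first (step 10) and expanded to the 14-membered ring in the final step.

Assumption: locants C1–C14 in the explanations are the ring positions of the target (C1 = CH(i-Pr), C2 = adjacent ketone, C4 = ester-bearing carbon, C6 and C13 = the other ketones), and commercial (R)-(−)-α-phellandrene of high enantiomeric purity is used.

**Route**

Step 1
Reactants: 1 pent-4-yn-1-ol
Product: 2 pent-4-ynal
Conditions: Dess–Martin periodinane, CH2Cl2, 0 °C → rt; solution used directly
Reagents that add atoms: none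
Why: Dess–Martin oxidation takes the primary alcohol to the aldehyde under mild conditions that leave the terminal alkyne untouched.

Step 2
Reactants: 2 pent-4-ynal
Product: 3 (2Z)-2-iodohept-2-en-6-yne
Conditions: Ph3PEt+ I−, n-BuLi, THF, 0 °C; I2, −78 °C; NaN(SiMe3)2, −20 °C; then 2, −78 °C → rt
Reagents that add atoms: ethyltriphenylphosphonium iodide, CC[P+](c1ccccc1)(c1ccccc1)c1ccccc1.[I-]; iodine, II
Why: Stork–Zhao-type Wittig olefination with the α-iodoethylidene ylide gives the trisubstituted (Z)-vinyl iodide (iodine cis to the chain), which later fixes the Z geometry of the C11=C12 enone.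

Step 3
Reactants: 3 (2Z)-2-iodohept-2-en-6-yne
Product: 5 (3E,7Z)-8-iodo-4-methylnona-3,7-dien-2-one, via alkenylalane 4 (not isolated)
Conditions: AlMe3 (2.5 equiv), Cp2ZrCl2 (0.25 equiv), CH2Cl2, 0 °C → rt; then AcCl, −30 → 0 °C
Reagents that add atoms: trimethylaluminium, C[Al](C)C; acetyl chloride, CC(Cl)=O
Why: Negishi zirconium-catalysed carboalumination adds methyl and aluminium syn and regioselectively across the terminal alkyne (E geometry at C7=C8), and acylation of the alkenylalane with retention gives the methyl enone while the vinyl iodide is untouched.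

Step 4
Reactants: 6 (R)-(−)-α-phellandrene [(5R)-2-methyl-5-(propan-2-yl)cyclohexa-1,3-diene]
Product: 7 (2R)-4-oxo-2-(propan-2-yl)pentanoic acid
Conditions: RuCl3 (3 mol %), NaIO4 (8 equiv), EtOAc/MeCN/H2O, 0 °C → rt
Reagents that add atoms: sodium periodate, [Na+].[O-]I(=O)(=O)=O
Why: RuO4-mediated oxidative cleavage of both double bonds of the conjugated diene turns the ring CH next to the stereocentre into CO2H and the methyl-bearing carbon into a methyl ketone, and the purchased stereocentre is not involved.

Step 5
Reactants: 7 (2R)-4-oxo-2-(propan-2-yl)pentanoic acid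
Product: 8 (2R)-2-(propan-2-yl)butanedioic acid
Conditions: NaOCl (aq, 3.5 equiv), NaOH, H2O, 0 °C → rt; then HCl
Reagents that add atoms: sodium hypochlorite, [Na+].[O-]Cl (oxygen of the new CO2H, delivered as hydroxide)
Why: the haloform reaction (as in levulinic acid to succinic acid) removes the methyl carbon, and the stereocentre sits α to a carboxylate so base does not epimerise it.

Step 6
Reactants: 8 (2R)-2-(propan-2-yl)butanedioic acid
Product: 9 (3R)-3-(propan-2-yl)oxolane-2,5-dione
Conditions: AcCl, reflux; evaporate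
Reagents that add atoms: none
Why: cyclodehydration of a succinic acid with acetyl chloride gives the five-membered anhydride without affecting the stereocentre.

Step 7
Reactants: 9 (3R)-3-(propan-2-yl)oxolane-2,5-dione
Product: 10 (3R)-3-(propan-2-yl)oxolan-2-one
Conditions: LiBH(s-Bu)3 (2.2 equiv), THF, −78 °C → rt; then 6 M HCl
Reagents that add atoms: none
Why: the bulky hydride attacks the less hindered carbonyl, the one remote from the isopropyl-bearing carbon, and acidification lactonises the hydroxy acid (regioselective anhydride reduction) to the α-isopropyl lactone.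

Step 8
Reactants: 5 (3E,7Z)-8-iodo-4-methylnona-3,7-dien-2-one; 10 (3R)-3-(propan-2-yl)oxolan-2-one
Product: 12 (3R,7E,11Z)-1-hydroxy-12-iodo-8-methyl-3-(propan-2-yl)trideca-7,11-diene-4,6-dione, via lithium enolate 11 (not isolated)
Conditions: 5 (2 equiv), LiN(i-Pr)2 (2 equiv), THF, −78 °C; then 10 (1 equiv), −78 → −20 °C; AcOH quench; excess 5 recovered
Reagents that add atoms: none
Why: kinetic α′-deprotonation of the methyl enone gives the cross-conjugated enolate 11, which C-acylates on the lactone carbonyl (Claisen-type condensation) and is trapped as the lithium diketonate, so no free amide base is present to epimerise the α-stereocentre of the lactone.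

Step 9
Reactants: 12 (3R,7E,11Z)-1-hydroxy-12-iodo-8-methyl-3-(propan-2-yl)trideca-7,11-diene-4,6-dione
Product: 13 (3R,7E,11Z)-12-iodo-8-methyl-4,6-dioxo-3-(propan-2-yl)trideca-7,11-dienal
Conditions: Dess–Martin periodinane (1.3 equiv), CH2Cl2, 0 °C; used at once
Reagents that add atoms: none
Why: Dess–Martin oxidation takes the primary alcohol (open form of the hemiketal equilibrium) to the aldehyde under non-basic conditions that do not start aldol chemistry of the β-diketone.

Step 10
Reactants: 13 (3R,7E,11Z)-12-iodo-8-methyl-4,6-dioxo-3-(propan-2-yl)trideca-7,11-dienal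
Product: 14 (4E,8Z,12R)-10-hydroxy-5,9-dimethyl-12-(propan-2-yl)cyclododeca-4,8-diene-1,3-dione (both C10 epimers)
Conditions: CrCl2 (10 equiv), NiCl2 (0.1 equiv), DMSO/THF, 2 mM, slow addition, rt
Reagents that add atoms: none
Why: the intramolecular Nozaki–Hiyama–Kishi reaction (nickel-mediated activation of the vinyl iodide, transfer to chromium, aldehyde-selective addition with retention of the Z geometry) closes the 12-membered ring at high dilution; the new carbinol centre is not controlled and is erased in step 11.

Step 11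
Reactants: 14 (4E,8Z,12R)-10-hydroxy-5,9-dimethyl-12-(propan-2-yl)cyclododeca-4,8-diene-1,3-dione
Product: 15 (4R,7Z,11E)-7,11-dimethyl-4-(propan-2-yl)cyclododeca-7,11-diene-1,3,6-trione
Conditions: Dess–Martin periodinane (1.5 equiv), CH2Cl2, 0 °C → rt
Reagents that add atoms: none
Why: Dess–Martin oxidation of the allylic alcohol gives the Z-enone without double-bond isomerisation and tolerates the β-diketone.

Step 12
Reactants: 15 (4R,7Z,11E)-7,11-dimethyl-4-(propan-2-yl)cyclododeca-7,11-diene-1,3,6-trione; 16 methyl prop-2-ynoate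
Product: 18 methyl sarcoate [methyl (1E,4E,8Z,12R)-5,9-dimethyl-3,10,13-trioxo-12-(propan-2-yl)cyclotetradeca-1,4,8-triene-1-carboxylate], via cyclobutenol photoadduct 17 (not isolated)
Conditions: 16 (20 equiv), CH2Cl2 (5 mM in 15), 365 nm LED, 10 °C, argon
Reagents that add atoms: none
Why: Proposed new method: 365 nm light excites the hydrogen-bonded enol of the β-diketone (the only strong absorber above 350 nm), which should add the electron-poor alkyne head-to-head (alkyne CH to the less hindered enol carbon C6, ester-bearing carbon to C3, through a 1,4-diradical whose two centres are both carbonyl-stabilised) to give the cis-fused cyclobutenol 17, whose strain-driven retro-aldol opening cleaves the old C3–C6 bond and leaves C4=C5 in the ring with C3 and C6 necessarily cis (the required 1E geometry), while kinetic protonation of the dienol at C3 gives 18 under neutral conditions that spare the C1 stereocentre and the acidic C3 methylene; the closest known chemistry is the de Mayo reaction of enolised 1,3-diketones with alkenes and the enone–alkyne photocycloadditions used for two-carbon ring expansion, neither of which has been shown on a macrocyclic β-diketone or used to make a cis-ene-1,5-dione of this kind.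

**Compound list**

1 | pent-4-yn-1-ol | C#CCCCO | starting material
2 | pent-4-ynal | C#CCCC=O | intermediate
3 | (2Z)-2-iodohept-2-en-6-yne | C#CCC/C=C(/C)I | intermediate
4 | [(1E,5Z)-6-iodo-2-methylhepta-1,5-dien-1-yl]dimethylalane | C[Al](C)/C=C(\C)CC/C=C(/C)I | intermediate
5 | (3E,7Z)-8-iodo-4-methylnona-3,7-dien-2-one | CC(=O)/C=C(\C)CC/C=C(/C)I | intermediate
6 | (R)-(−)-α-phellandrene, (5R)-2-methyl-5-(propan-2-yl)cyclohexa-1,3-diene | CC1=CC=C[C@@H](C(C)C)C1 | starting material
7 | (2R)-4-oxo-2-(propan-2-yl)pentanoic acid | OC(=O)[C@@H](C(C)C)CC(C)=O | intermediate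
8 | (2R)-2-(propan-2-yl)butanedioic acid | OC(=O)[C@@H](C(C)C)CC(=O)O | intermediate
9 | (3R)-3-(propan-2-yl)oxolane-2,5-dione | O=C1[C@@H](C(C)C)CC(=O)O1 | intermediate
10 | (3R)-3-(propan-2-yl)oxolan-2-one | O=C1[C@@H](C(C)C)CCO1 | intermediate
11 | lithium (3E,7Z)-8-iodo-4-methylnona-1,3,7-trien-2-olate | C=C(O[Li])/C=C(\C)CC/C=C(/C)I | intermediate
12 | (3R,7E,11Z)-1-hydroxy-12-iodo-8-methyl-3-(propan-2-yl)trideca-7,11-diene-4,6-dione | OCC[C@H](C(C)C)C(=O)CC(=O)/C=C(\C)CC/C=C(/C)I | intermediate
13 | (3R,7E,11Z)-12-iodo-8-methyl-4,6-dioxo-3-(propan-2-yl)trideca-7,11-dienal | O=CC[C@H](C(C)C)C(=O)CC(=O)/C=C(\C)CC/C=C(/C)I | intermediate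
14 | (4E,8Z,12R)-10-hydroxy-5,9-dimethyl-12-(propan-2-yl)cyclododeca-4,8-diene-1,3-dione, C10 epimers | OC1C[C@H](C(C)C)C(=O)CC(=O)/C=C(\C)CC/C=C1/C | intermediate
15 | (4R,7Z,11E)-7,11-dimethyl-4-(propan-2-yl)cyclododeca-7,11-diene-1,3,6-trione | O=C1C[C@H](C(C)C)C(=O)CC(=O)/C=C(\C)CC/C=C1/C | intermediate
16 | methyl prop-2-ynoate (methyl propiolate) | C#CC(=O)OC | starting material
17 | methyl (2E,6Z,10R)-1-hydroxy-3,7-dimethyl-8,11-dioxo-10-(propan-2-yl)bicyclo[10.2.0]tetradeca-2,6,13-triene-13-carboxylate, cis ring fusion | O=C1C[C@H](C(C)C)C(=O)C2C(C(=O)OC)=CC2(O)/C=C(\C)CC/C=C1/C | intermediate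
18 | methyl sarcoate, methyl (1E,4E,8Z,12R)-5,9-dimethyl-3,10,13-trioxo-12-(propan-2-yl)cyclotetradeca-1,4,8-triene-1-carboxylate | COC(=O)/C1=C/C(=O)/C=C(\C)CC/C=C(/C)C(=O)C[C@H](C(C)C)C(=O)C1 | target

**Step count**

Total steps: 12. Longest linear sequence: 9 (steps 4–12, from 6).

**Steps most likely to fail**

Step 12 (the new photochemical ring expansion). The alkyne may add with the wrong orientation or at the other enol terminus, and the two enones may isomerise (E/Z) under irradiation. The fallback sets out from 15 (with 16 as the source of the reagent) and returns at 18, using the classical alkene de Mayo reaction followed by a sulfoxide elimination. Thiophenol is added to 16 (cat. Et3N, then equilibration) to give methyl (2E)-3-(phenylsulfanyl)prop-2-enoate F7. Irradiating 15 with this push–pull alkene (sulfur-bearing carbon to the enol carbon, ester-bearing carbon to C3) and retro-aldol opening gives the 14-membered sulfide methyl (4E,8Z,12R)-5,9-dimethyl-3,10,13-trioxo-2-(phenylsulfanyl)-12-(propan-2-yl)cyclotetradeca-4,8-diene-1-carboxylate F8. mCPBA at −78 °C gives the sulfoxide methyl (4E,8Z,12R)-2-(benzenesulfinyl)-5,9-dimethyl-3,10,13-trioxo-12-(propan-2-yl)cyclotetradeca-4,8-diene-1-carboxylate F9. Warming F9 in toluene (60–80 °C) causes syn-elimination toward the only β-hydrogen (on C4) and gives 18. This fallback is still photochemical, so it answers the alkyne-specific risks (reactivity, orientation) but not enone photoisomerisation.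

Step 10 (Nozaki–Hiyama–Kishi macrocyclisation). Keto aldehyde 13 can cyclise by attack of the β-diketone on the aldehyde, and the free diketone can bind or protonate the organochromium species. The fallback sets out from 10 and 5 and returns at 15; it reverses the order of the two unions so the ring is closed by C-acylation. Lactone 10 is opened with MeNH(OMe)·HCl/AlMe3 to (2R)-4-hydroxy-N-methoxy-N-methyl-2-(propan-2-yl)butanamide F3, which is oxidised with Dess–Martin periodinane to (2R)-N-methoxy-N-methyl-4-oxo-2-(propan-2-yl)butanamide F4. Intermolecular Nozaki–Hiyama–Kishi coupling of F4 with vinyl iodide 5 gives (2R,5Z,9E)-4-hydroxy-N-methoxy-N,5,9-trimethyl-11-oxo-2-(propan-2-yl)dodeca-5,9-dienamide F5. Dess–Martin oxidation gives (2R,5Z,9E)-N-methoxy-N,5,9-trimethyl-4,11-dioxo-2-(propan-2-yl)dodeca-5,9-dienamide F6. Slow addition of F6 to LiN(SiMe3)2 in THF at −78 °C closes the 12-membered ring by intramolecular acylation of the methyl-ketone enolate on the Weinreb amide and gives 15.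

Step 8 (acylation of enolate 11 by the α-branched lactone). The hindered lactone may react slowly, and proton transfer from its α-position would erode the stereocentre. The fallback sets out from 10 and 4 and returns at 12; it exchanges the roles of nucleophile and electrophile so the stereocentre sits on the enolate partner, where kinetic deprotonation occurs at the methyl group. MeLi (1 equiv, THF, −78 °C) opens 10 to (3R)-5-hydroxy-3-(propan-2-yl)pentan-2-one F1 (in equilibrium with its cyclic hemiketal). Alkenylalane 4 is quenched with methyl chloroformate instead of acetyl chloride to give methyl (2E,6Z)-7-iodo-3-methylocta-2,6-dienoate F2. The dianion of F1 (LiN(i-Pr)2, 2.1 equiv: alkoxide plus kinetic methyl enolate) is acylated by F2 in a crossed Claisen condensation to give 12.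

**Further compounds**

F1 | step 8 | (3R)-5-hydroxy-3-(propan-2-yl)pentan-2-one | CC(=O)[C@@H](C(C)C)CCO
F2 | step 8 | methyl (2E,6Z)-7-iodo-3-methylocta-2,6-dienoate | COC(=O)/C=C(\C)CC/C=C(/C)I
F3 | step 10 | (2R)-4-hydroxy-N-methoxy-N-methyl-2-(propan-2-yl)butanamide | OCC[C@H](C(C)C)C(=O)N(C)OC
F4 | step 10 | (2R)-N-methoxy-N-methyl-4-oxo-2-(propan-2-yl)butanamide | O=CC[C@H](C(C)C)C(=O)N(C)OC
F5 | step 10 | (2R,5Z,9E)-4-hydroxy-N-methoxy-N,5,9-trimethyl-11-oxo-2-(propan-2-yl)dodeca-5,9-dienamide | CC(=O)/C=C(\C)CC/C=C(/C)C(O)C[C@H](C(C)C)C(=O)N(C)OC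
F6 | step 10 | (2R,5Z,9E)-N-methoxy-N,5,9-trimethyl-4,11-dioxo-2-(propan-2-yl)dodeca-5,9-dienamide | CC(=O)/C=C(\C)CC/C=C(/C)C(=O)C[C@H](C(C)C)C(=O)N(C)OC
F7 | step 12 | methyl (2E)-3-(phenylsulfanyl)prop-2-enoate | COC(=O)/C=C/Sc1ccccc1
F8 | step 12 | methyl (4E,8Z,12R)-5,9-dimethyl-3,10,13-trioxo-2-(phenylsulfanyl)-12-(propan-2-yl)cyclotetradeca-4,8-diene-1-carboxylate | COC(=O)C1C(Sc2ccccc2)C(=O)/C=C(\C)CC/C=C(/C)C(=O)C[C@H](C(C)C)C(=O)C1
F9 | step 12 | methyl (4E,8Z,12R)-2-(benzenesulfinyl)-5,9-dimethyl-3,10,13-trioxo-12-(propan-2-yl)cyclotetradeca-4,8-diene-1-carboxylate | COC(=O)C1C(S(=O)c2ccccc2)C(=O)/C=C(\C)CC/C=C(/C)C(=O)C[C@H](C(C)C)C(=O)C1
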